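**Retrosynthetic overview**
1. Ring C (the pyran) is closed last, through the O1–C2 bond: the ring A phenoxide displaces the primary mesylate of the (S)-2,3-diarylpropanol 12. Rings A and B come intact from 4-bromoresorcinol and 2,6-dimethoxyphenol.
2. Key disconnection C3–C1′: enantioselective α-arylation of 3-arylpropanal 10 (as a chiral enamine) with ring B used as an aryl cation equivalent, the aryl(mesityl)iodonium salt 6. Two natively nucleophilic carbons (enamine α-carbon and electron-rich arene carbon) are joined, and C3 (S) is set in this bond-forming step.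
3. Salt 6 comes from 2,6-dimethoxyphenol: O-silylation, bromination, branched-selective Suzuki prenylation (gives the 1,1-dimethylallyl group), then C–H iodonium formation.
4. Aldehyde 10 comes from 4-bromoresorcinol: bis-silylation, then Heck reaction with allyl alcohol.

Assumption: the target is the (3S)-isoflavan (CIP descriptor read from the SMILES); the facial sense in step 7 is assigned from the usual imidazolidinone enamine model, and the (2S,5S) catalyst would be used instead if the observed sense were opposite.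

**Route**

Step 1
Reactants: 1 2,6-dimethoxyphenol
Product: 2 (2,6-dimethoxyphenoxy)triisopropylsilane
Conditions: TIPSCl, imidazole, DMF, 40 °C
Reagents that add atoms: triisopropylsilyl chloride, CC(C)[Si](Cl)(C(C)C)C(C)C
Why: Imidazole-promoted O-silylation masks the only phenol, so the ring is not oxidised by the trivalent-iodine reagent of step 4 and the silyl group can be removed by fluoride at the end.

Step 2
Reactants: 2 (2,6-dimethoxyphenoxy)triisopropylsilane
Product: 3 (3-bromo-2,6-dimethoxyphenoxy)triisopropylsilane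
Conditions: NBS (1.0 equiv), MeCN, 0 °C to rt
Reagents that add atoms: N-bromosuccinimide, O=C1CCC(=O)N1Br
Why: Electrophilic aromatic bromination goes to C3, which is ortho to one methoxy and para to the other, whereas the position para to the bulky, twisted silyloxy group is not activated, and one equivalent of NBS stops at the monobromide.

Step 3
Reactants: 3 (3-bromo-2,6-dimethoxyphenoxy)triisopropylsilane; 4 3-methylbut-2-enylboronic acid pinacol ester (prenylBpin, 1.5 equiv)
Product: 5 [2,6-dimethoxy-3-(2-methylbut-3-en-2-yl)phenoxy]triisopropylsilane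
Conditions: Pd(OAc)2 (2 mol %), 2-{bis[3,5-bis(trifluoromethyl)phenyl]phosphino}-3,6-dimethoxy-2′,4′,6′-triisopropylbiphenyl (4 mol %), K3PO4 (aq), MeCN, 70 °C
Reagents that add atoms: none
Why: Ligand-controlled γ-selective Suzuki–Miyaura allylation, in which SE2′ transmetalation places palladium on the tertiary carbon and fast reductive elimination from the electron-poor phosphine complex should give the 1,1-dimethylallyl arene rather than the linear prenyl isomer (the branched/linear ratio depends on the ligand and must be confirmed on this substrate).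

Step 4
Reactants: 5 [2,6-dimethoxy-3-(2-methylbut-3-en-2-yl)phenoxy]triisopropylsilane
Product: 6 [2,4-dimethoxy-5-(2-methylbut-3-en-2-yl)-3-(triisopropylsilyloxy)phenyl](2,4,6-trimethylphenyl)iodonium trifluoromethanesulfonate
Conditions: MesI(OH)OTs (1.05 equiv), CF3CH2OH/CH2Cl2, 0 °C to rt; then NaOTf (aq) wash
Reagents that add atoms: hydroxy(tosyloxy)iodomesitylene, Cc1cc(C)c(I(O)OS(=O)(=O)c2ccc(C)cc2)c(C)c1; sodium trifluoromethanesulfonate, [Na+].[O-]S(=O)(=O)C(F)(F)F
Why: Koser-type electrophilic aromatic substitution by the trivalent-iodine reagent occurs at the only ring position ortho/para to both methoxy groups and should be much faster than attack on the hindered monosubstituted alkene, giving a diaryliodonium salt whose mesityl group is the non-transferred one.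

Step 5
Reactants: 7 4-bromobenzene-1,3-diol (4-bromoresorcinol)
Product: 8 4-bromo-1,3-bis(tert-butyldimethylsilyloxy)benzene
Conditions: TBSCl (2.2 equiv), imidazole, DMF, rt
Reagents that add atoms: tert-butyldimethylsilyl chloride, CC(C)(C)[Si](C)(C)Cl
Why: Standard imidazole-promoted bis-silylation protects both phenols as fluoride-labile ethers that tolerate the Heck reaction, the copper/amine arylation and NaBH4.

Step 6
Reactants: 8 4-bromo-1,3-bis(tert-butyldimethylsilyloxy)benzene; 9 prop-2-en-1-ol (allyl alcohol, 1.5 equiv)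
Product: 10 3-[2,4-bis(tert-butyldimethylsilyloxy)phenyl]propanal
Conditions: Pd(OAc)2 (3 mol %), P(t-Bu)3·HBF4 (6 mol %), Cy2NMe, dioxane, 80 °C
Reagents that add atoms: none
Why: Heck arylation of allyl alcohol at the terminal carbon is followed by β-hydride elimination toward the carbinol carbon, and the resulting enol tautomerises to the saturated 3-arylpropanal.

Step 7
Reactants: 10 3-[2,4-bis(tert-butyldimethylsilyloxy)phenyl]propanal (1.5 equiv); 6 aryl(mesityl)iodonium triflate (1.0 equiv)
Product: 12 (2S)-3-[2,4-bis(tert-butyldimethylsilyloxy)phenyl]-2-[2,4-dimethoxy-5-(2-methylbut-3-en-2-yl)-3-(triisopropylsilyloxy)phenyl]propan-1-ol, via alpha-aryl aldehyde 11 (not isolated)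
Conditions: CuBr (10 mol %), (2R,5R)-5-benzyl-2-tert-butyl-3-methylimidazolidin-4-one·CCl3CO2H (10 mol %), NaHCO3, PhMe/Et2O 2:1, 23 °C; then MeOH, NaBH4, 0 °C
Reagents that add atoms: none
Why: Copper/amine dual-catalysed enantioselective α-arylation of an aldehyde with a diaryliodonium salt, in which CuBr takes the less hindered ring B aryl from 6 as an electrophilic aryl–copper species (formally trivalent copper, the electron-rich arene carbon reacting with reversed polarity) that is attacked by the E-enamine on the Re face left open by the catalyst benzyl group, setting C3 as S, and immediate NaBH4 reduction removes the epimerisable aldehyde.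

Step 8
Reactants: 12 (2S)-3-[2,4-bis(tert-butyldimethylsilyloxy)phenyl]-2-[2,4-dimethoxy-5-(2-methylbut-3-en-2-yl)-3-(triisopropylsilyloxy)phenyl]propan-1-ol
Product: 15 (3S)-3-[3-hydroxy-2,4-dimethoxy-5-(2-methylbut-3-en-2-yl)phenyl]chroman-7-ol (target), via mesylate 13 (not isolated), via triphenol mesylate 14 (not isolated)
Conditions: MsCl (1.05 equiv), Et3N, CH2Cl2, 0 °C; evaporate; TBAF (4 equiv), THF (0.02 M), 0 °C to rt; NH4Cl (aq)
Reagents that add atoms: none
Why: Mesylation of the primary alcohol followed by fluoride desilylation unmasks the ortho phenoxide of ring A, which closes ring C by intramolecular SN2 (6-exo-tet Williamson etherification) at the CH2 carbon, so the stereocentre is untouched and the two remaining silyl groups are lost in the same operation.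

**Compound list**
1 | 2,6-dimethoxyphenol | COc1cccc(OC)c1O | starting material
2 | (2,6-dimethoxyphenoxy)triisopropylsilane | COc1cccc(OC)c1O[Si](C(C)C)(C(C)C)C(C)C | intermediate
3 | (3-bromo-2,6-dimethoxyphenoxy)triisopropylsilane | COc1ccc(Br)c(OC)c1O[Si](C(C)C)(C(C)C)C(C)C | intermediate
4 | 4,4,5,5-tetramethyl-2-(3-methylbut-2-en-1-yl)-1,3,2-dioxaborolane (prenylBpin) | CC(C)=CCB1OC(C)(C)C(C)(C)O1 | starting material
5 | [2,6-dimethoxy-3-(2-methylbut-3-en-2-yl)phenoxy]triisopropylsilane | C=CC(C)(C)c1ccc(OC)c(O[Si](C(C)C)(C(C)C)C(C)C)c1OC | intermediate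
6 | [2,4-dimethoxy-5-(2-methylbut-3-en-2-yl)-3-(triisopropylsilyloxy)phenyl](2,4,6-trimethylphenyl)iodonium trifluoromethanesulfonate | C=CC(C)(C)c1cc([I+]c2c(C)cc(C)cc2C)c(OC)c(O[Si](C(C)C)(C(C)C)C(C)C)c1OC.[O-]S(=O)(=O)C(F)(F)F | intermediate
7 | 4-bromobenzene-1,3-diol | Oc1ccc(Br)c(O)c1 | starting material
8 | 4-bromo-1,3-bis(tert-butyldimethylsilyloxy)benzene | CC(C)(C)[Si](C)(C)Oc1ccc(Br)c(O[Si](C)(C)C(C)(C)C)c1 | intermediate
9 | prop-2-en-1-ol | C=CCO | starting material
10 | 3-[2,4-bis(tert-butyldimethylsilyloxy)phenyl]propanal | O=CCCc1ccc(O[Si](C)(C)C(C)(C)C)cc1O[Si](C)(C)C(C)(C)C | intermediate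
11 | (2S)-3-[2,4-bis(tert-butyldimethylsilyloxy)phenyl]-2-[2,4-dimethoxy-5-(2-methylbut-3-en-2-yl)-3-(triisopropylsilyloxy)phenyl]propanal | C=CC(C)(C)c1cc([C@@H](C=O)Cc2ccc(O[Si](C)(C)C(C)(C)C)cc2O[Si](C)(C)C(C)(C)C)c(OC)c(O[Si](C(C)C)(C(C)C)C(C)C)c1OC | intermediate
12 | (2S)-3-[2,4-bis(tert-butyldimethylsilyloxy)phenyl]-2-[2,4-dimethoxy-5-(2-methylbut-3-en-2-yl)-3-(triisopropylsilyloxy)phenyl]propan-1-ol | C=CC(C)(C)c1cc([C@@H](CO)Cc2ccc(O[Si](C)(C)C(C)(C)C)cc2O[Si](C)(C)C(C)(C)C)c(OC)c(O[Si](C(C)C)(C(C)C)C(C)C)c1OC | intermediate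
13 | (2S)-3-[2,4-bis(tert-butyldimethylsilyloxy)phenyl]-2-[2,4-dimethoxy-5-(2-methylbut-3-en-2-yl)-3-(triisopropylsilyloxy)phenyl]propyl methanesulfonate | C=CC(C)(C)c1cc([C@@H](COS(C)(=O)=O)Cc2ccc(O[Si](C)(C)C(C)(C)C)cc2O[Si](C)(C)C(C)(C)C)c(OC)c(O[Si](C(C)C)(C(C)C)C(C)C)c1OC | intermediate
14 | (2S)-3-(2,4-dihydroxyphenyl)-2-[3-hydroxy-2,4-dimethoxy-5-(2-methylbut-3-en-2-yl)phenyl]propyl methanesulfonate (present as its phenoxides) | C=CC(C)(C)c1cc([C@@H](COS(C)(=O)=O)Cc2ccc(O)cc2O)c(OC)c(O)c1OC | intermediate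
15 | (3S)-3-[3-hydroxy-2,4-dimethoxy-5-(2-methylbut-3-en-2-yl)phenyl]chroman-7-ol | C=CC(C)(C)c1cc([C@H]2COc3cc(O)ccc3C2)c(OC)c(O)c1OC | target

**Step count**
Total: 8 steps. Longest linear sequence: 6 steps (steps 1, 2, 3, 4, 7, 8, from 2,6-dimethoxyphenol); the ring A branch (steps 5, 6) joins at step 7.

**Three steps most likely to fail, with fallbacks**

Step 7 (key α-arylation). The risks are slow transfer of the hindered, electron-rich ring B aryl from 6, and an ee below the roughly 90% typical of this reaction type. The fallback leaves the aldehyde oxidation level and enamine activation. It sets out from 10, which is oxidised (NaClO2, NaH2PO4, 2-methyl-2-butene, t-BuOH/H2O) to 3-[2,4-bis(tert-butyldimethylsilyloxy)phenyl]propanoic acid F1. The acid is converted through its pivaloyl mixed anhydride (PivCl, Et3N; then lithiated oxazolidin-2-one) into 3-{3-[2,4-bis(tert-butyldimethylsilyloxy)phenyl]propanoyl}oxazolidin-2-one F2. Enolisation and O-silylation (LiN(SiMe3)2, Me3SiCl, THF, −78 °C) give 3-{(Z)-3-[2,4-bis(tert-butyldimethylsilyloxy)phenyl]-1-(trimethylsilyloxy)prop-1-en-1-yl}oxazolidin-2-one F3. F3 is arylated with 6 under Cu(OTf)2 and 2,2′-(propane-2,2-diyl)bis(4-phenyl-4,5-dihydrooxazole) (the ligand enantiomer that gives the S product) to the configurationally stable 3-{(2S)-3-[2,4-bis(tert-butyldimethylsilyloxy)phenyl]-2-[2,4-dimethoxy-5-(2-methylbut-3-en-2-yl)-3-(triisopropylsilyloxy)phenyl]propanoyl}oxazolidin-2-one F4. LiBH4 reduction (THF/MeOH, 0 °C) then returns to the route at 12.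

Step 3 (branched-selective prenylation). The risk is a mixture of linear and branched isomers at a hindered, electron-rich bromide. The fallback builds the quaternary carbon in two classical operations and sets out from 3. Palladium-catalysed α-arylation of 2-methylpropanal (Pd(OAc)2, rac-BINAP, Cs2CO3, dioxane, 80 °C) gives 2-[2,4-dimethoxy-3-(triisopropylsilyloxy)phenyl]-2-methylpropanal F5. Wittig methylenation (Ph3PCH3Br, KOt-Bu, THF, 0 °C) then returns to the route at 5.

Step 4 (iodonium formation beside an alkene). The risk is oxidation of the vinyl group by the trivalent-iodine reagent. The fallback changes the order so that the alkene is introduced after the key bond, and sets out from 3. Treatment with MesI(OH)OTs and then NaOTf gives [5-bromo-2,4-dimethoxy-3-(triisopropylsilyloxy)phenyl](2,4,6-trimethylphenyl)iodonium trifluoromethanesulfonate F6. Arylation of 10 with F6 under the step 7 conditions gives (2S)-3-[2,4-bis(tert-butyldimethylsilyloxy)phenyl]-2-[5-bromo-2,4-dimethoxy-3-(triisopropylsilyloxy)phenyl]propanal F7 (not isolated). NaBH4 reduction gives (2S)-3-[2,4-bis(tert-butyldimethylsilyloxy)phenyl]-2-[5-bromo-2,4-dimethoxy-3-(triisopropylsilyloxy)phenyl]propan-1-ol F8. The branched-selective Suzuki coupling of F8 with 4 (step 3 conditions) returns to the route at 12.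

**Further compounds**
F1 | step 7 | 3-[2,4-bis(tert-butyldimethylsilyloxy)phenyl]propanoic acid | OC(=O)CCc1ccc(O[Si](C)(C)C(C)(C)C)cc1O[Si](C)(C)C(C)(C)C
F2 | step 7 | 3-{3-[2,4-bis(tert-butyldimethylsilyloxy)phenyl]propanoyl}oxazolidin-2-one | O=C(CCc1ccc(O[Si](C)(C)C(C)(C)C)cc1O[Si](C)(C)C(C)(C)C)N1CCOC1=O
F3 | step 7 | 3-{(Z)-3-[2,4-bis(tert-butyldimethylsilyloxy)phenyl]-1-(trimethylsilyloxy)prop-1-en-1-yl}oxazolidin-2-one | C[Si](C)(C)O/C(N1CCOC1=O)=C\Cc1ccc(O[Si](C)(C)C(C)(C)C)cc1O[Si](C)(C)C(C)(C)C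
F4 | step 7 | 3-{(2S)-3-[2,4-bis(tert-butyldimethylsilyloxy)phenyl]-2-[2,4-dimethoxy-5-(2-methylbut-3-en-2-yl)-3-(triisopropylsilyloxy)phenyl]propanoyl}oxazolidin-2-one | C=CC(C)(C)c1cc([C@@H](C(=O)N2CCOC2=O)Cc2ccc(O[Si](C)(C)C(C)(C)C)cc2O[Si](C)(C)C(C)(C)C)c(OC)c(O[Si](C(C)C)(C(C)C)C(C)C)c1OC
F5 | step 3 | 2-[2,4-dimethoxy-3-(triisopropylsilyloxy)phenyl]-2-methylpropanal | CC(C)(C=O)c1ccc(OC)c(O[Si](C(C)C)(C(C)C)C(C)C)c1OC
F6 | step 4 | [5-bromo-2,4-dimethoxy-3-(triisopropylsilyloxy)phenyl](2,4,6-trimethylphenyl)iodonium trifluoromethanesulfonate | COc1c([I+]c2c(C)cc(C)cc2C)cc(Br)c(OC)c1O[Si](C(C)C)(C(C)C)C(C)C.[O-]S(=O)(=O)C(F)(F)F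
F7 | step 4 | (2S)-3-[2,4-bis(tert-butyldimethylsilyloxy)phenyl]-2-[5-bromo-2,4-dimethoxy-3-(triisopropylsilyloxy)phenyl]propanal | COc1c(Br)cc([C@@H](C=O)Cc2ccc(O[Si](C)(C)C(C)(C)C)cc2O[Si](C)(C)C(C)(C)C)c(OC)c1O[Si](C(C)C)(C(C)C)C(C)C
F8 | step 4 | (2S)-3-[2,4-bis(tert-butyldimethylsilyloxy)phenyl]-2-[5-bromo-2,4-dimethoxy-3-(triisopropylsilyloxy)phenyl]propan-1-ol | COc1c(Br)cc([C@@H](CO)Cc2ccc(O[Si](C)(C)C(C)(C)C)cc2O[Si](C)(C)C(C)(C)C)c(OC)c1O[Si](C(C)C)(C(C)C)C(C)C
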